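At late times D has become Q, and that Q can stand free, sit on X as X.Q, or be lost for good to Q2.

    D → Q (k1 = 0.25 /s, Ea1 = 74.0 kJ/mol)
    X + Q ⇌ X.Q (K2 = 8.7 /M, k2 = 0.071 /M/s, Ea2 = 51.0 kJ/mol, ΔH2 = −34.0 kJ/mol)
    2 Q → Q2 (k3 = 0.031 /M/s, Ea3 = 54.0 kJ/mol)
    (constants at 70 °C)

the same everywhere: D 0.50 M; X 0.475 M; time 25 s

| flask | temperature |
|---|---|
| noon | 85 °C |
| autumn | 70 °C |
| dawn | 115 °C |
| spring | 100 °C |

* the flask with the highest amount of Q, in percent of the D charged ("all alike" if they lie within 1.5 percentage points) (noon / autumn / dawn / spring / all alike)
* final Q, as a percentage of the D charged, in noon
* final Q, as a percentage of the D charged, in autumn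
* final Q, as a percentage of the D charged, in dawn
* final Q, as a percentage of the D charged, in spring

- a species is counted by the D in it: one Q2 counts as two
- for a step with 2 of a species take k times the square, and two of it per event
- the list of constants is for 70 °C, to be carried to other temperatures by the activation energies and enthalpies

Two chemists dispute the order of the flasks. Both treat D as Q from the start, because its half-life, ln(2) over its rate constant, is 2.77 s in autumn and 0.137 s in dawn, each shorter than the run.

The binder looks to the equilibrium of X with Q. Holding X at its charge, the free share f of the Q is one over one plus the equilibrium constant times X. In autumn, with the constant at 8.7 /M, f is 19.5 %. In dawn heat lowers the constant to 2.19 /M, and f is 49.1 %, so the binder expects more Q in dawn than in autumn.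

The dimer advocate sets X aside. Two Q must meet, so the loss slows as Q thins, and the reciprocal of Q climbs in a straight line with time. That leaves 56.3 % of the D as Q in autumn, but 12.6 % in dawn, so this side expects more Q in autumn than in dawn.

My own reckoning asks who has had time to act. Freezing X at its charge makes binding pseudo-first-order. Its binding time τ, 23.9 s in autumn, is one over the sum of the forward constant times X and the backward constant, the time in which binding closes all but about a third of its distance to equilibrium. In dawn τ is 1.90 s.

In autumn τ is about as long as the run, so binding is still under way, and I place Q between 19.5 % and 56.3 %. In dawn τ is far shorter than the run, so I take f to hold after the opening seconds. Free Q dimerises and X.Q does not, so the reciprocal of the pool of Q and X.Q climbs at f squared times the earlier slope. That leaves Q at 18.3 %, less than even my low autumn figure. I therefore side with the dimer advocate on the order.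

The forecast takes that side too and names autumn: 42 % there, 28 % in noon, 23 % in spring and 16 % in dawn, my dawn figure being higher than its own. Its ground is: “Hotter flasks dimerise faster and bind less, but Q2 wins overall”.

The simulation puts more Q in autumn than in any other flask: 43.2 %, against 26.5 % in noon, 21.7 % in spring and 16.3 % in dawn. In autumn, step one was still running at 6.00 s, with 22.3 % of the D left and Q at 65.2 %; by 25.0 s, with D at 0.193 %, Q was made at 3.85 % of the rate it was used, each step taken net, beside 32.9 % as X.Q and 23.7 % as Q2. After about one τ, 23.9 s, free Q was 56.8 % of the autumn pool, above f. The binder's region is dawn, where τ is 1.90 s: at 25.0 s free Q was 51.3 % of the pool, against an f of 49.1 % reckoned with X at its charge.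

(Its constants are those of an exercise; no experiment stands behind them.)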